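(The constants stand for no real mixture; the flask was simulated.)

The leftover came first: the flask held more coupling partner, 0.150 M, than substrate, 0.10 M, so substrate was the limiting reagent and some coupling partner had to remain.

substrate 0.10 M; coupling partner 0.150 M; time 20 h

    substrate ⇌ tautomer (K1 = 2.1, k1 = 0.0017 s⁻¹)
    substrate + coupling partner → isomer of the product (k2 = 0.0074 M⁻¹ s⁻¹)
    coupling partner + tautomer → target (k3 = 0.17 M⁻¹ s⁻¹)
    tautomer → side product (k4 = 0.0032 s⁻¹)
    2 substrate → homo dimer (k5 = 0.0010 M⁻¹ s⁻¹)

- in percentages every species weighs as the substrate in it: one homo dimer counts as two
- for a step with 2 of a species take k times the square, and two of it per event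
- run time (flask): 20 h

* target at 20 h, in percent of the substrate charged
* amount of target if the flask were left three thousand times as long, in percent of the substrate charged

I froze the coupling partner, which made the step to isomer of the product pseudo-first-order; the step to tautomer was first order already, and the step to homo dimer stayed second order in substrate. Substrate became tautomer at k1 and isomer of the product at k2 times that level. Those two rates match at k1 over k2, 0.230 M; I called this level the reach. Tautomer was caught at 0.0255 s⁻¹ and lost otherwise, by return or decay, at 0.00401 s⁻¹. Because capture was faster, I held tautomer at a low steady level. So target over isomer, the selectivity factor, came to the reach divided by the level plus 0.0236 M.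

With coupling partner and substrate at their charged levels, substrate went to target at 0.00147 s⁻¹, to isomer at 0.00111 s⁻¹, to side product at 1.84 × 10⁻⁴ s⁻¹ and to homo dimer at 2.00 × 10⁻⁴ s⁻¹. Target's share was 49.6%. The weak link was the frozen level, since those shares used 0.0870 M of coupling partner. So I reforged it: I took the level midway, 0.106 M, and the dimer rate at half its first value. The four rates became 0.00139 s⁻¹, 7.88 × 10⁻⁴ s⁻¹, 2.46 × 10⁻⁴ s⁻¹ and 1.00 × 10⁻⁴ s⁻¹. Substrate's half-life was then 0.0762 h, far shorter than the run, and target stands on the left of no step. I committed to 55.1% at the time asked and 55.1% left long.

The forecast said 55% and 55%: "The tautomer is captured quickly by the excess coupling partner".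

The flask gave 54.5% and, left long, 54.5%. At the midway level the reach gives target over isomer as 1.77; this flask ended with 54.5% target and 31.4% isomer. The neighbour charged with 0.38 M of coupling partner kept 75% of it, so its midway level was 0.332 M, above the reach. The reach gives that neighbour a ratio of 0.647, and it ended with 37.5% target and 58.1% isomer.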